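- Product in the south run forms at first at a fraction 0.0158 min⁻¹ of the charged substrates per minute, and between 30.0 min and 60.0 min at 0.00460 min⁻¹, slower by a factor 0.292.
- Substrate loss between those windows gives a factor 0.576, leaving a further factor 0.507 unexplained. From 60.0 min to 90.0 min the total moves −0.2 percentage points, inside the scatter, so the south run stands at 54.6 % with substrate left.

| flask | left-handed substrate | right-handed substrate | solid reagent | free catalyst | racemization catalyst | remark | time |
|---|---|---|---|---|---|---|---|
| south-east | 0.050 M | 0.050 M | 1 equiv | 18 mol% | 10 mol% | run made earlier |  |
| south | 0.050 M | 0.050 M | 4 equiv | 18 mol% | 10 mol% | run made earlier |  |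
| flask | 0.050 M | 0.050 M | 2.00 equiv | 18 mol% | 10 mol% |  | 80 min |

- south-east (time / min: left-handed product / %, right-handed product / %): 12.0: 14.7, 3.8; 30.0: 27.8, 9.6; 60.0: 31.8, 10.5; 90.0: 33.3, 12.4
- south (time / min: left-handed product / %, right-handed product / %): 12.0: 14.1, 4.8; 30.0: 31.5, 9.4; 60.0: 38.8, 15.9; 90.0: 41.2, 13.3

(scatter of a reading: 1 percentage point)

- free catalyst is single-handed; left-handed substrate and right-handed substrate are mirror images of each other, charged as a racemate, each of them at the stated concentration
- as a solid, counted per litre of solution: solid reagent
- at the start none of the solid reagent is in solution
- an excess is below zero if the other one leads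

* left-handed product and right-handed product together, in percent of the left-handed substrate and right-handed substrate charged together, at 80 min
* excess of left-handed product over right-handed product in the product at 80 min
* whether the exchange between left-handed substrate and right-handed substrate keeps pace with the reaction: how far the product's excess at 80 min gets from its value without exchange to its value with instant exchange (above 80 % keeps pace, below 20 % hardly takes part, else lags behind)

- Suppose free catalyst is lost by a step sharing the making's other factors. Dividing the substrates' relative rate by the catalyst's rate then removes time, so the logarithm of substrate charged over substrate left at the stop grows in proportion to catalyst charged.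
- That logarithm per unit of catalyst loading, read from the south run as 4.39, is the reach per catalyst.
- The south-east run stands at 44.0 %, under the half of the substrates that its solid reagent covers if each product takes one. The flask has twice that solid, so this reckoning takes the reach and gives the flask 54.6 %; it offers nothing on excess or exchange.
- The forecast differs on yield: 50 %, with an excess of left-handed product of 48 % and an exchange that lags behind, adding “The data barely discriminate, so partial exchange is the best guess”.
- The flask gives a yield of 53.6 % and an excess of left-handed product of 50.6 %, and its exchange keeps pace, 86 % of the way from the no-exchange excess to the instant-exchange excess.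

    partner + free catalyst + left-handed substrate → free catalyst + left-handed product (k = 610 M⁻² min⁻¹)
    partner + free catalyst + right-handed substrate → free catalyst + right-handed product (k = 190 M⁻² min⁻¹)
    left-handed substrate + racemization catalyst ⇌ right-handed substrate + racemization catalyst, rate k3*[racemization catalyst]*[left-handed substrate] forward; the back reaction follows from the equilibrium constant (k = 31.0 M⁻¹ min⁻¹)
    solid reagent ⇌ partner, rate k4*(cs4 - [partner]) while solid is left; crystals form when [partner] > cs4 (solubility = 28.0 mM, k = 0.140 min⁻¹)
    free catalyst ⇌ dormant form (K = 0.320, k = 0.240 min⁻¹)
    partner + free catalyst → spent catalyst (k = 4.60 M⁻¹ min⁻¹)

- With the substrates as charged, the making of both products in the flask runs 8.70 times faster than the loss to spent catalyst, and both steps need partner and free catalyst. At 80.0 min the flask holds 0.325 % of the catalyst charged as free catalyst and 99.6 % as spent catalyst, with 46 % of the left-handed substrate charged still there.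
- For the neighbour with 31 mol% free catalyst, the reach of 4.39 gives 74.4 %; the computed yield is 72.3 %.

The runs were generated by integration for substances that don't exist, and the scatter is random.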